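Neither earlier run changes the reagent charge, so an order in reagent cannot be read off a pair of runs; it has to be built from what the catalyst holds.

the same everywhere: left-handed substrate 0.23 M; right-handed substrate 0.23 M

|  | reagent | free catalyst | remark |
|---|---|---|---|
| dusk | 1.5 equiv | 6.7 mol% | run made earlier |
| autumn | 1.5 equiv | 15 mol% | run made earlier |
| flask | 1.50 equiv | 10 mol% |  |

- dusk (time / h: left-handed product / %, left-handed substrate / %): 1.33: 3.9, 45.3; 4.00: 9.6, 38.9; 8.00: 14.5, 34.5; 10.0: 16.6, 32.7; 15.0: 21.2, 28.4; 20.0: 24.4, 25.7
- autumn (time / h: left-handed product / %, left-handed substrate / %): 1.33: 7.8, 39.4; 4.00: 17.2, 30.8; 8.00: 25.0, 23.4; 10.0: 26.4, 21.2; 15.0: 30.7, 17.8; 20.0: 34.1, 14.5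

(standard deviation of a reading: 0.3 percentage points)

- free catalyst is single-handed; left-handed substrate and right-handed substrate are mirror images of each other, charged as a racemate, each of them at the stated concentration
- what is bound to the catalyst counts as converted
- no earlier run changes the charge of reagent; that part of a forecast is a guess

- apparent order in reagent when 10% of the left-handed substrate and right-handed substrate together are converted (percent change of the rate of making left-handed product for one percent more reagent charged)

The autumn run shows the cycle in slow motion. Left-handed substrate that has left solution but is absent from the product sits on the catalyst. At 1.33 h in autumn that held amount reads 2.8 percentage points of the charge, or 37.3% of the catalyst. Divided by the mean rate of making left-handed product, it gives 0.477 h, the held life: the time a held left-handed substrate waits to become product.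

In the middle of autumn, at 10.0 h, the held share reads 32.0%. At 20.0 h it reads 18.7%, while the held life has stretched to 2.06 h, a reading with the scatter of 0.3 points on each number.

A life that stretches as the run proceeds reads as a step that needs reagent. Taking the life as inverse to [reagent], the rate is the held amount over the life, and the order is one plus the percent rise of the held amount per percent of reagent. In autumn 62.7% of the catalyst stands off the left-handed side at 1.33 h. If right-handed substrate holds it, reagent releases it, so this reckoning puts the order at one or a little above.

The forecast differs and gives 0.6, with the remark “No run varied reagent”.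

The flask gives 1.4.

    free catalyst + left-handed substrate ⇌ catalyst intermediate A (K = 38.0 M⁻¹, k = 6.00 M⁻¹ min⁻¹)
    free catalyst + right-handed substrate ⇌ catalyst intermediate B (K = 110 M⁻¹, k = 1.80 M⁻¹ min⁻¹)
    reagent + catalyst intermediate A → free catalyst + left-handed product (k = 0.120 M⁻¹ min⁻¹)
    reagent + catalyst intermediate B → free catalyst + right-handed product (k = 0.0410 M⁻¹ min⁻¹)
    reagent ⇌ dormant form (K = 0.450, k = 8.70 × 10⁻⁴ min⁻¹)

At 0.744 h the flask makes left-handed product at 0.0170 M h⁻¹, so the held life puts 35.3% of its catalyst on catalyst intermediate A. Twice the reagent multiplies that rate by 2.54. With the life cut by a factor 2, the reckoned share rises to 44.8%. At 2.00 h the flask's resting state is catalyst intermediate B, at 64.9% against 30.0% for catalyst intermediate A. With the falling back of catalyst intermediate A to free catalyst + left-handed substrate taken away, the flask's order falls from 1.4 to 0.98, the largest single effect.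

The numbers in the tables are simulated for an exercise; noise was put on by code.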